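**Plan**

1. Drimane numbering is used: ring A = C1–C5, C10; ring B = C5–C10; C11 and C12 are the carboxyl carbons on C9 and C8. The enabling feature is the γ-oxo ester array C6(O)–C7H2–C8(CO2R) of ring B, the retron of a one-carbon enlargement of a cyclic β-keto ester.
2. Cuts, in order: the O6–acyl ester and the two tert-butyl esters; C7 is excised and C6–C8 rejoined (ring B becomes the five-membered ring C5–C6–C8–C9–C10); C6–C8 (Dieckmann); C9–C10 (ester-enolate Claisen), back to β-cyclocitral (1), via its alcohol (2), and but-3-enoic acid (3).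
3. Forward: ring A is bought; the Claisen step joins the chain at C10; hydroboration and oxidation give the triester; Dieckmann closure makes the five-membered ring; a radical one-carbon ring expansion inserts C7 and creates ring B; reduction, acylation and ester cleavage finish.
4. Stereochemistry: C10 and C9 from a reagent-controlled chair Claisen transition state; C5 from hydroboration anti to the axial methyls; C8 from hydrogen-atom transfer anti to the axial C10 methyl; C6 from hydride attack on the same open α face.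

Key step: step 11

Assumption: the (R,R)-boron controller is taken to deliver the (2S,1′R) acid 6 (if the sense proves opposite, the (S,S)-controller is used with no other change); 1, 3 and the trienoic acid 17 are taken as purchasable.

Step 1
Reactants: 1 β-cyclocitral (2,6,6-trimethylcyclohex-1-ene-1-carbaldehyde)
Product: 2 β-cyclogeraniol ((2,6,6-trimethylcyclohex-1-en-1-yl)methanol)
Conditions: NaBH4, MeOH, 0 °C
Reagents that add atoms: none
Why: Borohydride 1,2-reduction of the hindered enal should give the primary allylic alcohol; no stereocentre is formed.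

Step 2
Reactants: 2 β-cyclogeraniol; 3 but-3-enoic acid
Product: 4 (2,6,6-trimethylcyclohex-1-en-1-yl)methyl but-3-enoate
Conditions: DCC, DMAP (5 mol%), CH2Cl2, 0 °C
Reagents that add atoms: but-3-enoic acid (3), C=CCC(=O)O
Why: Steglich esterification of a primary alcohol; low temperature and little DMAP should keep the β,γ-unsaturated acyl group from moving into conjugation.

Step 3
Reactants: 4 (2,6,6-trimethylcyclohex-1-en-1-yl)methyl but-3-enoate
Product: 6 (2S)-2-[(1R)-1,3,3-trimethyl-2-methylidenecyclohexyl]but-3-enoic acid, via boron dienolate 5 (not isolated)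
Conditions: (4R,5R)-2-bromo-1,3-bis{[3,5-bis(trifluoromethyl)phenyl]sulfonyl}-4,5-diphenyl-1,3,2-diazaborolidine (preformed, 1.2 equiv), Et3N, toluene–hexane, −78 °C, then −20 → 4 °C; aqueous work-up
Reagents that add atoms: none
Why: Soft enolisation should give the boron dienolate with the vinyl group cis to the allylic oxygen, and its chair [3,3] shift (enantioselective Ireland–Claisen rearrangement, as known for geranyl but-3-enoate-type esters) forms the C9–C10 bond on the alkene face chosen by the controller, setting the quaternary C10 and C9 together with the vinyl and the C10 methyl both axial in the transition state, which later places C11 cis to the C10 methyl.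

Step 4
Reactants: 6 (2S)-2-[(1R)-1,3,3-trimethyl-2-methylidenecyclohexyl]but-3-enoic acid
Product: 7 tert-butyl (2S)-2-[(1R)-1,3,3-trimethyl-2-methylidenecyclohexyl]but-3-enoate
Conditions: O-tert-butyl-N,N'-diisopropylisourea, CH2Cl2, rt
Reagents that add atoms: O-tert-butyl-N,N'-diisopropylisourea, CC(C)N=C(OC(C)(C)C)NC(C)C
Why: O-alkylation of the acid by the protonated isourea under neutral conditions should avoid both conjugation of the vinyl group and acid-induced lactonisation onto the methylidene group.

Step 5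
Reactants: 7 tert-butyl (2S)-2-[(1R)-1,3,3-trimethyl-2-methylidenecyclohexyl]but-3-enoate
Product: 9 tert-butyl (2S)-4-hydroxy-2-[(1S,2S)-2-(hydroxymethyl)-1,3,3-trimethylcyclohexyl]butanoate, via bis-alkylborane 8 (not isolated)
Conditions: BH3·THF (excess), THF, 0 °C → rt; then 30% H2O2, aq. NaOH, 0 °C
Reagents that add atoms: hydrogen peroxide, OO
Why: Hydroboration–oxidation puts oxygen on both terminal carbons (C12 and C6); at the methylidene group hydrogen should enter C5 from the face opposite the axial methyls on C4 and C10, giving H-5 trans to the C10 methyl.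

Step 6
Reactants: 9 tert-butyl (2S)-4-hydroxy-2-[(1S,2S)-2-(hydroxymethyl)-1,3,3-trimethylcyclohexyl]butanoate
Product: 10 (1S,2R)-2-[(2S)-1-tert-butoxy-3-carboxy-1-oxopropan-2-yl]-2,6,6-trimethylcyclohexane-1-carboxylic acid
Conditions: TEMPO (cat.), NaOCl (cat.), NaClO2, MeCN–phosphate buffer (pH 6.7), 35 °C
Reagents that add atoms: sodium chlorite, [Na+].[O-]Cl=O; water, O
Why: TEMPO/chlorite oxidation should take both primary alcohols to the acids without touching the tert-butyl ester or any stereocentre.

Step 7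
Reactants: 10 (1S,2R)-2-[(2S)-1-tert-butoxy-3-carboxy-1-oxopropan-2-yl]-2,6,6-trimethylcyclohexane-1-carboxylic acid
Product: 11 (1S,2R)-2-[(2S)-1,4-di-tert-butoxy-1,4-dioxobutan-2-yl]-2,6,6-trimethylcyclohexane-1-carboxylic acid
Conditions: Boc2O (1.1 equiv), DMAP (cat.), t-BuOH–THF, rt
Reagents that add atoms: di-tert-butyl dicarbonate, CC(C)(C)OC(=O)OC(=O)OC(C)(C)C; tert-butanol, CC(C)(C)O (either can supply the tert-butyl group)
Why: Mixed-anhydride tert-butyl esterification is very sensitive to hindrance, so the open C12 acid should react while the C6 acid, flanked by two quaternary carbons, is left.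

Step 8
Reactants: 11 (1S,2R)-2-[(2S)-1,4-di-tert-butoxy-1,4-dioxobutan-2-yl]-2,6,6-trimethylcyclohexane-1-carboxylic acid
Product: 12 methyl (1S,2R)-2-[(2S)-1,4-di-tert-butoxy-1,4-dioxobutan-2-yl]-2,6,6-trimethylcyclohexane-1-carboxylate
Conditions: MeI, K2CO3, DMF, rt
Reagents that add atoms: iodomethane, CI
Why: The hindered carboxylate is alkylated on oxygen (SN2 at iodomethane), which does not need access to the carbonyl carbon.

Step 9
Reactants: 12 methyl (1S,2R)-2-[(2S)-1,4-di-tert-butoxy-1,4-dioxobutan-2-yl]-2,6,6-trimethylcyclohexane-1-carboxylate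
Product: 13 di-tert-butyl (1S,2S,3aS,7aS)-4,4,7a-trimethyl-3-oxooctahydro-1H-indene-1,2-dicarboxylate
Conditions: LiN(SiMe3)2 (2.2 equiv), THF, −78 → 0 °C; AcOH quench
Reagents that add atoms: none
Why: Dieckmann condensation: only C8 is readily deprotonated, its enolate attacks the sole methyl ester (5-exo-trig) to give the trans-fused five-membered β-keto ester, whose acidity drives the closure, while the tert-butyl esters are neither attacked nor exchanged.

Step 10
Reactants: 13 di-tert-butyl (1S,2S,3aS,7aS)-4,4,7a-trimethyl-3-oxooctahydro-1H-indene-1,2-dicarboxylate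
Product: 14 di-tert-butyl (1R,2S,3aS,7aS)-2-(bromomethyl)-4,4,7a-trimethyl-3-oxooctahydro-1H-indene-1,2-dicarboxylate
Conditions: NaH (1.05 equiv), THF–DMPU, 0 °C; CH2Br2 (excess), rt → 50 °C
Reagents that add atoms: dibromomethane, BrCBr
Why: C-Alkylation of the β-keto ester enolate with dibromomethane is the standard entry to Dowd–Beckwith substrates; the bromomethyl group should enter anti to the C9 ester, but this centre is erased in the next step.

Step 11
Reactants: 14 di-tert-butyl (1R,2S,3aS,7aS)-2-(bromomethyl)-4,4,7a-trimethyl-3-oxooctahydro-1H-indene-1,2-dicarboxylate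
Product: 15 di-tert-butyl (1S,2S,4aS,8aS)-5,5,8a-trimethyl-4-oxodecahydronaphthalene-1,2-dicarboxylate
Conditions: (Me3Si)3SiH (1.3 equiv) and AIBN (0.2 equiv) added slowly by syringe pump, benzene (5 mM), 80 °C
Reagents that add atoms: none
Why: The silyl radical abstracts bromine from 14, the primary C7 radical adds 3-exo-trig to the C6 carbonyl, and the cyclopropyloxy radical opens by β-scission of the old C6–C8 bond, which puts C7 between C6 and C8 and leaves a tertiary, ester-stabilised radical at C8 (the closest known reaction type is the Dowd–Beckwith one-carbon ring expansion of 2-(halomethyl) β-keto esters). Ring B is thus closed by 3-exo-trig addition followed by fragmentation (formally a 6-endo result), turning the five-membered ring C5–C6–C8–C9–C10 into the six-membered ring. The only new stereocentre, C8, is set when the silane delivers hydrogen to the planar radical from the α face, because the β face is screened by the axial C10 methyl (1,3 to C8) and by the equatorial C9 ester, so the C12 ester should end up axial and cis to the C9 ester. The step needs rearrangement to outrun direct reduction of the C7 radical, which slow addition of the poor hydrogen donor (Me3Si)3SiH at high dilution should secure, and regioselective β-scission, which the ester on C8 and the strain released on going from trans-hydrindanone to trans-decalone should secure.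

Step 12
Reactants: 15 di-tert-butyl (1S,2S,4aS,8aS)-5,5,8a-trimethyl-4-oxodecahydronaphthalene-1,2-dicarboxylate
Product: 16 di-tert-butyl (1S,2S,4R,4aS,8aS)-4-hydroxy-5,5,8a-trimethyldecahydronaphthalene-1,2-dicarboxylate
Conditions: NaBH4, MeOH–THF, −20 → 0 °C
Reagents that add atoms: none
Why: Hydride should attack the C6 ketone from the α face because the β face carries three syn-axial groups (C10 methyl, 4β-methyl, C8 ester), giving the axial 6β-alcohol; the tert-butyl ester on C8 should resist lactonisation by the neighbouring hydroxyl.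

Step 13
Reactants: 16 di-tert-butyl (1S,2S,4R,4aS,8aS)-4-hydroxy-5,5,8a-trimethyldecahydronaphthalene-1,2-dicarboxylate; 17 (2E,4E,6E)-octa-2,4,6-trienoic acid
Product: 19 di-tert-butyl (1S,2S,4R,4aS,8aS)-5,5,8a-trimethyl-4-[(2E,4E,6E)-octa-2,4,6-trienoyloxy]decahydronaphthalene-1,2-dicarboxylate, via mixed anhydride 18 (not isolated)
Conditions: 17, 2,4,6-trichlorobenzoyl chloride, Et3N, THF, rt; then 16, DMAP, toluene, rt → 40 °C
Reagents that add atoms: (2E,4E,6E)-octa-2,4,6-trienoic acid (17), C/C=C/C=C/C=C/C(=O)O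
Why: Yamaguchi esterification: the mixed anhydride acylates DMAP and the acylpyridinium should transfer the trienoyl group to the hindered axial alcohol with retention at C6 and without change of the triene geometry.

Step 14
Reactants: 19 di-tert-butyl (1S,2S,4R,4aS,8aS)-5,5,8a-trimethyl-4-[(2E,4E,6E)-octa-2,4,6-trienoyloxy]decahydronaphthalene-1,2-dicarboxylate
Product: 20 (1S,2S,4R,4aS,8aS)-5,5,8a-trimethyl-4-[(2E,4E,6E)-octa-2,4,6-trienoyloxy]decahydronaphthalene-1,2-dicarboxylic acid (CNP0462207.1)
Conditions: TFA–CH2Cl2 (1:4), 0 °C → rt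
Reagents that add atoms: none
Why: Acidolysis of the tert-butyl esters (loss of isobutene) should free both acids without hydrolysing the trienoate or epimerising the axial C8 centre, which a basic hydrolysis would endanger.

**Compound list**

1 | β-cyclocitral (2,6,6-trimethylcyclohex-1-ene-1-carbaldehyde) | CC1=C(C=O)C(C)(C)CCC1 | starting material
2 | β-cyclogeraniol ((2,6,6-trimethylcyclohex-1-en-1-yl)methanol) | CC1=C(CO)C(C)(C)CCC1 | intermediate
3 | but-3-enoic acid | C=CCC(=O)O | starting material
4 | (2,6,6-trimethylcyclohex-1-en-1-yl)methyl but-3-enoate | C=CCC(=O)OCC1=C(C)CCCC1(C)C | intermediate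
5 | boron dienolate of 4: (1Z)-1-[(2,6,6-trimethylcyclohex-1-en-1-yl)methoxy]buta-1,3-dien-1-yl ester of the (4R,5R)-diazaborolidine controller, vinyl cis to the allylic oxygen | C=C/C=C(\OCC1=C(C)CCCC1(C)C)OB1N(S(=O)(=O)c2cc(cc(c2)C(F)(F)F)C(F)(F)F)[C@H](c2ccccc2)[C@@H](c2ccccc2)N1S(=O)(=O)c1cc(cc(c1)C(F)(F)F)C(F)(F)F | intermediate (not isolated)
6 | (2S)-2-[(1R)-1,3,3-trimethyl-2-methylidenecyclohexyl]but-3-enoic acid | C=C[C@H](C(=O)O)[C@@]1(C)CCCC(C)(C)C1=C | intermediate
7 | tert-butyl (2S)-2-[(1R)-1,3,3-trimethyl-2-methylidenecyclohexyl]but-3-enoate | C=C[C@H](C(=O)OC(C)(C)C)[C@@]1(C)CCCC(C)(C)C1=C | intermediate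
8 | bis-alkylborane from 7 (drawn as the bis-BH2 adduct): tert-butyl (2S)-4-boranyl-2-[(1S,2S)-2-(boranylmethyl)-1,3,3-trimethylcyclohexyl]butanoate | [BH2]CC[C@H](C(=O)OC(C)(C)C)[C@@]1(C)CCCC(C)(C)[C@@H]1C[BH2] | intermediate (not isolated)
9 | tert-butyl (2S)-4-hydroxy-2-[(1S,2S)-2-(hydroxymethyl)-1,3,3-trimethylcyclohexyl]butanoate | OCC[C@H](C(=O)OC(C)(C)C)[C@@]1(C)CCCC(C)(C)[C@@H]1CO | intermediate
10 | (1S,2R)-2-[(2S)-1-tert-butoxy-3-carboxy-1-oxopropan-2-yl]-2,6,6-trimethylcyclohexane-1-carboxylic acid | OC(=O)C[C@H](C(=O)OC(C)(C)C)[C@@]1(C)CCCC(C)(C)[C@@H]1C(=O)O | intermediate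
11 | (1S,2R)-2-[(2S)-1,4-di-tert-butoxy-1,4-dioxobutan-2-yl]-2,6,6-trimethylcyclohexane-1-carboxylic acid | CC(C)(C)OC(=O)C[C@H](C(=O)OC(C)(C)C)[C@@]1(C)CCCC(C)(C)[C@@H]1C(=O)O | intermediate
12 | methyl (1S,2R)-2-[(2S)-1,4-di-tert-butoxy-1,4-dioxobutan-2-yl]-2,6,6-trimethylcyclohexane-1-carboxylate | CC(C)(C)OC(=O)C[C@H](C(=O)OC(C)(C)C)[C@@]1(C)CCCC(C)(C)[C@@H]1C(=O)OC | intermediate
13 | di-tert-butyl (1S,2S,3aS,7aS)-4,4,7a-trimethyl-3-oxooctahydro-1H-indene-1,2-dicarboxylate (trans ring fusion; C2 is epimerisable and is drawn trans to the C1 ester) | O=C1[C@@H](C(=O)OC(C)(C)C)[C@H](C(=O)OC(C)(C)C)[C@@]2(C)CCCC(C)(C)[C@H]12 | intermediate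
14 | di-tert-butyl (1R,2S,3aS,7aS)-2-(bromomethyl)-4,4,7a-trimethyl-3-oxooctahydro-1H-indene-1,2-dicarboxylate (C2 as expected; erased in step 11) | O=C1[C@](CBr)(C(=O)OC(C)(C)C)[C@H](C(=O)OC(C)(C)C)[C@@]2(C)CCCC(C)(C)[C@H]12 | intermediate
15 | di-tert-butyl (1S,2S,4aS,8aS)-5,5,8a-trimethyl-4-oxodecahydronaphthalene-1,2-dicarboxylate | O=C1C[C@H](C(=O)OC(C)(C)C)[C@H](C(=O)OC(C)(C)C)[C@@]2(C)CCCC(C)(C)[C@H]12 | intermediate
16 | di-tert-butyl (1S,2S,4R,4aS,8aS)-4-hydroxy-5,5,8a-trimethyldecahydronaphthalene-1,2-dicarboxylate | O[C@@H]1C[C@H](C(=O)OC(C)(C)C)[C@H](C(=O)OC(C)(C)C)[C@@]2(C)CCCC(C)(C)[C@H]12 | intermediate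
17 | (2E,4E,6E)-octa-2,4,6-trienoic acid | C/C=C/C=C/C=C/C(=O)O | starting material
18 | (2E,4E,6E)-octa-2,4,6-trienoic 2,4,6-trichlorobenzoic anhydride | C/C=C/C=C/C=C/C(=O)OC(=O)c1c(Cl)cc(Cl)cc1Cl | intermediate (not isolated)
19 | di-tert-butyl (1S,2S,4R,4aS,8aS)-5,5,8a-trimethyl-4-[(2E,4E,6E)-octa-2,4,6-trienoyloxy]decahydronaphthalene-1,2-dicarboxylate | C/C=C/C=C/C=C/C(=O)O[C@@H]1C[C@H](C(=O)OC(C)(C)C)[C@H](C(=O)OC(C)(C)C)[C@@]2(C)CCCC(C)(C)[C@H]12 | intermediate
20 | (1S,2S,4R,4aS,8aS)-5,5,8a-trimethyl-4-[(2E,4E,6E)-octa-2,4,6-trienoyloxy]decahydronaphthalene-1,2-dicarboxylic acid | C/C=C/C=C/C=C/C(=O)O[C@@H]1C[C@H](C(=O)O)[C@H](C(=O)O)[C@@]2(C)CCCC(C)(C)[C@H]12 | target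

**Totals**

Total step count: 14. Longest linear sequence: 14 steps (1 → 20); 3 and 17 are bought.

**Steps most likely to fail**

Step 3. What may go wrong: the [3,3] shift of the boron dienolate may be slow at the fully substituted, neopentyl-flanked allyl terminus, and the controller may give incomplete or opposite facial control. Fallback (resolution in place of asymmetric induction): starting from 4, LiN(iPr)2 and Me3SiCl in THF at −78 °C should give the (1E)-trimethylsilyl ketene acetal F1, which can be warmed to 60 °C for the Ireland–Claisen shift. Hydrolysis then gives the racemic acid, that is 6 together with its enantiomer (2R)-2-[(1S)-1,3,3-trimethyl-2-methylidenecyclohexyl]but-3-enoic acid F2. Crystallisation of the 1-phenylethylammonium salt of 6 F3 (enantiopure amine is used, of whichever series makes this salt the less soluble one) and acidification come back to the route at 6.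

Step 9. What may go wrong: attack of the C8 enolate on an ester carbonyl shielded by two flanking quaternary carbons may be too slow, so that epimerisation at C9 or C5 or intermolecular condensation takes over. Fallback (aldol and oxidation in place of acylation): starting from 11, BH3·THF should reduce only the free acid, giving di-tert-butyl (2S)-2-[(1S,2S)-2-(hydroxymethyl)-1,3,3-trimethylcyclohexyl]butanedioate F4. Dess–Martin oxidation gives di-tert-butyl (2S)-2-[(1S,2S)-2-formyl-1,3,3-trimethylcyclohexyl]butanedioate F5. LiN(SiMe3)2 at −78 °C should close the ring by intramolecular aldol addition to the much more accessible formyl group, giving di-tert-butyl (1S,3aS,7aS)-3-hydroxy-4,4,7a-trimethyloctahydro-1H-indene-1,2-dicarboxylate F6 (epimers at C2 and C3). A second Dess–Martin oxidation comes back to the route at 13.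

Step 11. What may go wrong: hydrogen-atom transfer to the C8 radical with poor facial selectivity, which would give the equatorial ester. Fallback (catalytic hydrogenation in place of radical hydrogen transfer to set C8): starting from 15 obtained in admixture with its C2 epimer di-tert-butyl (1S,2R,4aS,8aS)-5,5,8a-trimethyl-4-oxodecahydronaphthalene-1,2-dicarboxylate F7, IBX in DMSO at 70 °C should dehydrogenate both epimers to the single enone di-tert-butyl (1R,4aS,8aS)-5,5,8a-trimethyl-4-oxo-1,4,4a,5,6,7,8,8a-octahydronaphthalene-1,2-dicarboxylate F8. Only C7–C8 can become unsaturated, because the other α-carbon, C5, has only quaternary neighbours. H2 over Pd/C in EtOAc should then add from the α face, opposite the axial C10 methyl, and come back to the route at 15.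

**Further compounds**

F1 | step 3 | (1E)-1-[(2,6,6-trimethylcyclohex-1-en-1-yl)methoxy]-1-(trimethylsilyloxy)buta-1,3-diene | C=C/C=C(\OCC1=C(C)CCCC1(C)C)O[Si](C)(C)C
F2 | step 3 | (2R)-2-[(1S)-1,3,3-trimethyl-2-methylidenecyclohexyl]but-3-enoic acid | C=C[C@@H](C(=O)O)[C@]1(C)CCCC(C)(C)C1=C
F3 | step 3 | 1-phenylethylammonium (2S)-2-[(1R)-1,3,3-trimethyl-2-methylidenecyclohexyl]but-3-enoate (amine stereochemistry not shown) | C=C[C@H](C(=O)[O-])[C@@]1(C)CCCC(C)(C)C1=C.CC([NH3+])c1ccccc1
F4 | step 9 | di-tert-butyl (2S)-2-[(1S,2S)-2-(hydroxymethyl)-1,3,3-trimethylcyclohexyl]butanedioate | CC(C)(C)OC(=O)C[C@H](C(=O)OC(C)(C)C)[C@@]1(C)CCCC(C)(C)[C@@H]1CO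
F5 | step 9 | di-tert-butyl (2S)-2-[(1S,2S)-2-formyl-1,3,3-trimethylcyclohexyl]butanedioate | CC(C)(C)OC(=O)C[C@H](C(=O)OC(C)(C)C)[C@@]1(C)CCCC(C)(C)[C@@H]1C=O
F6 | step 9 | di-tert-butyl (1S,3aS,7aS)-3-hydroxy-4,4,7a-trimethyloctahydro-1H-indene-1,2-dicarboxylate (C2 and C3 epimers) | OC1C(C(=O)OC(C)(C)C)[C@H](C(=O)OC(C)(C)C)[C@@]2(C)CCCC(C)(C)[C@H]12
F7 | step 11 | di-tert-butyl (1S,2R,4aS,8aS)-5,5,8a-trimethyl-4-oxodecahydronaphthalene-1,2-dicarboxylate | O=C1C[C@@H](C(=O)OC(C)(C)C)[C@H](C(=O)OC(C)(C)C)[C@@]2(C)CCCC(C)(C)[C@H]12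
F8 | step 11 | di-tert-butyl (1R,4aS,8aS)-5,5,8a-trimethyl-4-oxo-1,4,4a,5,6,7,8,8a-octahydronaphthalene-1,2-dicarboxylate | O=C1C=C(C(=O)OC(C)(C)C)[C@H](C(=O)OC(C)(C)C)[C@@]2(C)CCCC(C)(C)[C@H]12
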